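**Plan**
- Retrosynthesis: both sp2–sp2 single bonds C10–C11 and C10'–C11' (carotenoid numbering) are cut at once, giving the C12 pentaenyl diiodide 11 (C11 to C11') and two identical C14 dienylaluminium units 12. Each unit 12 is cut further at C9–CH3/C10–Al (methylalumination of enyne 8), C8–C9 (ethynylation), C7=C8 (Takai olefination) and C6–C7 ([2,3]-shift).
- Enabling feature: the C2 axis through the midpoint of C15=C15' makes the two cut sites homotopic, so one enantiopure end unit serves twice. C9=C10 is an E-trisubstituted alkene with a methyl group on C9, which is what syn-methylalumination of a terminal alkyne delivers, with the metal on C10.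
- Forward order: the six-membered ring is bought (enone 1) and the chain is grown C7, then C8, then C9/C10 to enyne 8. The bought C10 dialdehyde 9 is extended to diiodide 11, and a telescoped methylalumination/two-fold Negishi coupling joins C14 + C12 + C14.
- Stereochemistry: C6 comes from a CBS reduction of 1 (R carbinol at the future C4), moved suprafacially to C6 by a Still–Wittig rearrangement that also places the ring alkene at C4=C5. No later step uses a base or acid able to remove the C6–H.
- Alkene geometry: Takai olefination (C7=C8, C11=C12, C11'=C12'), syn-carbometalation (C9=C10, C9'=C10') and the bought dial (C13=C14, C15=C15', C14'=C13').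

Key step: step 8

Assumption: 1 and 9 are taken as bought; carotenoid numbering (C1–C20, primed for the second half) is used when positions of the target are discussed.

**Step 1**
Reactants: 1 2,4,4-trimethylcyclohex-2-en-1-one
Product: 2 (1R)-2,4,4-trimethylcyclohex-2-en-1-ol
Conditions: (S)-2-methyl-CBS-oxazaborolidine [(3aS)-1-methyl-3,3-diphenyltetrahydro-1H,3H-pyrrolo[1,2-c][1,3,2]oxazaborole] (0.1 equiv), BH3·SMe2 (0.7 equiv), THF, −20 °C; MeOH, then aq. NH4Cl
Reagents that add atoms: none
Why: Corey–Bakshi–Shibata reduction, in which the ketone binds the oxazaborolidine boron anti to its larger 2-methylvinyl arm and the nitrogen-bound borane delivers hydride to one carbonyl face only, which with the S catalyst should give the R carbinol by 1,2-reduction without touching the ring alkene.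

**Step 2**
Reactants: 2 (1R)-2,4,4-trimethylcyclohex-2-en-1-ol
Product: 3 tributyl({[(1R)-2,4,4-trimethylcyclohex-2-en-1-yl]oxy}methyl)stannane
Conditions: KH (1.3 equiv), 18-crown-6 (cat.), THF, 0 °C; Bu3SnCH2I (1.2 equiv), 0 to 23 °C
Reagents that add atoms: tributyl(iodomethyl)stannane, CCCC[Sn](CI)(CCCC)CCCC
Why: Williamson etherification (SN2 at the primary iodomethyl carbon) by the potassium alkoxide, which leaves the C–O stereocentre untouched and installs the tin handle needed to generate the carbanion.

**Step 3**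
Reactants: 3 tributyl({[(1R)-2,4,4-trimethylcyclohex-2-en-1-yl]oxy}methyl)stannane
Product: 5 [(1S)-2,6,6-trimethylcyclohex-2-en-1-yl]methanol, via lithiomethyl ether 4 (not isolated)
Conditions: n-BuLi (1.3 equiv), THF, −78 °C; H2O
Reagents that add atoms: none
Why: Still–Wittig [2,3]-sigmatropic rearrangement, in which tin–lithium exchange gives carbanion 4 and its CH2 is delivered through a five-membered envelope transition state to the alkene terminus next to the gem-dimethyl carbon on the ring face that bears oxygen (suprafacial 1,3-transfer of chirality, R at C–O becoming S at the new C6), while the alkene moves to the C4=C5 position of the ε ring.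

**Step 4**
Reactants: 5 [(1S)-2,6,6-trimethylcyclohex-2-en-1-yl]methanol
Product: 6 (1S)-2,6,6-trimethylcyclohex-2-ene-1-carbaldehyde
Conditions: Dess–Martin periodinane (1.3 equiv), pyridine (3 equiv), CH2Cl2, 0 °C; used cold and without delay
Reagents that add atoms: none
Why: Dess–Martin oxidation of the primary alcohol under pyridine-buffered, near-neutral conditions, chosen so that the α-stereocentre (C6) of the β,γ-unsaturated aldehyde is not enolised and the ring alkene does not move into conjugation.

**Step 5**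
Reactants: 6 (1S)-2,6,6-trimethylcyclohex-2-ene-1-carbaldehyde
Product: 7 (6S)-6-[(E)-2-iodoethenyl]-1,5,5-trimethylcyclohex-1-ene
Conditions: CHI3 (2.5 equiv), CrCl2 (8 equiv), THF/1,4-dioxane, 0 to 23 °C, dark
Reagents that add atoms: iodoform, IC(I)I
Why: Takai olefination, in which the geminal dichromium carbenoid from CHI3 and CrCl2 adds to the aldehyde and eliminates to the E iodoalkene (E selectivity is highest for α-branched aldehydes), and the reagent is non-basic so C6 should keep its configuration.

**Step 6**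
Reactants: 7 (6S)-6-[(E)-2-iodoethenyl]-1,5,5-trimethylcyclohex-1-ene
Product: 8 (6S)-6-[(1E)-but-1-en-3-yn-1-yl]-1,5,5-trimethylcyclohex-1-ene
Conditions: HC≡CMgBr (2.5 equiv), ZnBr2 (2.5 equiv), THF, 0 °C; then 7, Pd(PPh3)4 (5 mol %), 23 °C
Reagents that add atoms: ethynylmagnesium bromide, C#C[Mg]Br
Why: Negishi alkynylation, in which zerovalent palladium inserts into the C–I bond with retention, ethynylzinc bromide transmetalates and reductive elimination gives the terminal E enyne directly, without a base or copper salt that could epimerise C6 or dimerise the alkyne.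

**Step 7**
Reactants: 9 (2E,4E,6E)-2,7-dimethylocta-2,4,6-trienedial
Product: 11 (1E,3E,5E,7E,9E)-1,10-diiodo-3,8-dimethyldeca-1,3,5,7,9-pentaene, via iodotetraenal 10 (not isolated)
Conditions: CHI3 (5 equiv), CrCl2 (16 equiv), THF/1,4-dioxane, 0 to 23 °C, dark; crystallised cold and used at once
Reagents that add atoms: iodoform, IC(I)I
Why: Two-fold Takai olefination of the two homotopic α-methyl enal termini, each expected to give the E iodoalkene by way of the mono-olefinated aldehyde 10, so that the bought E,E,E core (C13=C14, C15=C15', C14'=C13') is extended to the all-E C11–C11' diiodide.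

**Step 8**
Reactants: 8 (6S)-6-[(1E)-but-1-en-3-yn-1-yl]-1,5,5-trimethylcyclohex-1-ene (2.4 equiv); 11 (1E,3E,5E,7E,9E)-1,10-diiodo-3,8-dimethyldeca-1,3,5,7,9-pentaene (1.0 equiv)
Product: 14 (6S,6'S)-ε,ε-carotene, via dienylalane 12 (not isolated), via heptaenyl iodide 13 (not isolated)
Conditions: 8, AlMe3 (2 equiv per alkyne), Cp2ZrCl2 (0.25 equiv per alkyne), CH2Cl2, 0 to 23 °C; volatiles removed at 0.1 mbar; then THF/DMF, 11, Pd2(dba)3 (2.5 mol %), tri(2-furyl)phosphine (10 mol %), ZnCl2 (0.5 equiv, co-catalyst), 23 °C, dark; cold aq. NaHCO3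
Reagents that add atoms: trimethylaluminium, C[Al](C)C
Why: Zirconocene-catalysed syn-methylalumination adds CH3 to C9 and aluminium to C10 of terminal enyne 8 across one face of the alkyne to give the E dienylalane 12; its alkenyl group is passed through catalytic ZnCl2 to palladium that has inserted into a C–I bond of 11, reductive elimination forges C10–C11, and the same cycle on heptaenyl iodide 13 forges C10'–C11'. The closest known reaction type is the Negishi alkenyl–alkenyl cross-coupling of carboalumination-derived alkenylalanes with alkenyl iodides under palladium–zinc co-catalysis, run here in two directions on a bis(iodoalkene). No ring is closed and no stereocentre is created; the two new trisubstituted alkenes (C9=C10, C9'=C10') should be E because the addition is syn, and the two new sigma bonds should keep the E geometry of both partners because oxidative addition, transmetalation and reductive elimination all go with retention. The step needs regioselective methylalumination (secured by the terminal alkyne, which takes aluminium at its unsubstituted end, while the trisubstituted ring alkene is inert), transfer of alkenyl and not methyl from aluminium (secured by the much faster alkenyl transmetalation through zinc and by stripping excess AlMe3), and complete two-fold coupling (secured by the excess of 12 over 11, whose homotopic C–I ends react independently). The doubly allylic C6–H meets neither base nor protic acid, so the S configuration set in step 3 should be carried into both ends.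

**Compound list**
1 | 2,4,4-trimethylcyclohex-2-en-1-one | O=C1CCC(C)(C)C=C1C | starting material
2 | (1R)-2,4,4-trimethylcyclohex-2-en-1-ol | O[C@@H]1CCC(C)(C)C=C1C | intermediate
3 | tributyl({[(1R)-2,4,4-trimethylcyclohex-2-en-1-yl]oxy}methyl)stannane | CCCC[Sn](CCCC)(CCCC)CO[C@@H]1CCC(C)(C)C=C1C | intermediate
4 | ({[(1R)-2,4,4-trimethylcyclohex-2-en-1-yl]oxy}methyl)lithium | [Li]CO[C@@H]1CCC(C)(C)C=C1C | intermediate (not isolated)
5 | [(1S)-2,6,6-trimethylcyclohex-2-en-1-yl]methanol | CC1=CCCC(C)(C)[C@@H]1CO | intermediate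
6 | (1S)-2,6,6-trimethylcyclohex-2-ene-1-carbaldehyde | CC1=CCCC(C)(C)[C@@H]1C=O | intermediate
7 | (6S)-6-[(E)-2-iodoethenyl]-1,5,5-trimethylcyclohex-1-ene | CC1=CCCC(C)(C)[C@@H]1/C=C/I | intermediate
8 | (6S)-6-[(1E)-but-1-en-3-yn-1-yl]-1,5,5-trimethylcyclohex-1-ene | CC1=CCCC(C)(C)[C@@H]1/C=C/C#C | intermediate
9 | (2E,4E,6E)-2,7-dimethylocta-2,4,6-trienedial | O=C/C(C)=C/C=C/C=C(C)/C=O | starting material
10 | (2E,4E,6E,8E)-9-iodo-2,7-dimethylnona-2,4,6,8-tetraenal | O=C/C(C)=C/C=C/C=C(C)/C=C/I | intermediate (not isolated)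
11 | (1E,3E,5E,7E,9E)-1,10-diiodo-3,8-dimethyldeca-1,3,5,7,9-pentaene | I/C=C/C(C)=C/C=C/C=C(C)/C=C/I | intermediate
12 | dimethyl{(1E,3E)-2-methyl-4-[(1S)-2,6,6-trimethylcyclohex-2-en-1-yl]buta-1,3-dien-1-yl}alumane | CC1=CCCC(C)(C)[C@@H]1/C=C/C(C)=C/[Al](C)C | intermediate (not isolated)
13 | (6S)-6-[(1E,3E,5E,7E,9E,11E,13E)-14-iodo-3,7,12-trimethyltetradeca-1,3,5,7,9,11,13-heptaen-1-yl]-1,5,5-trimethylcyclohex-1-ene | CC1=CCCC(C)(C)[C@@H]1/C=C/C(C)=C/C=C/C(C)=C/C=C/C=C(C)/C=C/I | intermediate (not isolated)
14 | (6S,6'S)-ε,ε-carotene | CC1=CCCC(C)(C)[C@@H]1/C=C/C(C)=C/C=C/C(C)=C/C=C/C=C(C)/C=C/C=C(C)/C=C/[C@@H]1C(C)=CCCC1(C)C | target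

**Step count**
Total: 8 steps. Longest linear sequence: 7 steps (steps 1 to 6, then step 8).

**Steps most likely to fail**

Step 8. The diiodide may be lost by reduction or E/Z isomerisation under the organoaluminium–palladium conditions, methyl may be transferred in place of alkenyl, and the reaction may stall after the first coupling because the titre of the alane is not known exactly. The fallback sets out from 8 and 9 and comes back at 14, with the polarity reversed and both partners isolated.
- 8 would be methylaluminated as in step 8 (12) and the alane quenched with I2 in THF at −30 °C to give (6S)-6-[(1E,3E)-4-iodo-3-methylbuta-1,3-dien-1-yl]-1,5,5-trimethylcyclohex-1-ene F1, which is purified.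
- 9 would be treated with 2-(dichloromethyl)-4,4,5,5-tetramethyl-1,3,2-dioxaborolane, CrCl2 and LiI in THF (Takai–Utimoto borylolefination). This passes through (2E,4E,6E,8E)-2,7-dimethyl-9-(4,4,5,5-tetramethyl-1,3,2-dioxaborolan-2-yl)nona-2,4,6,8-tetraenal F2 and should give 2,2'-[(1E,3E,5E,7E,9E)-3,8-dimethyldeca-1,3,5,7,9-pentaene-1,10-diyl]bis(4,4,5,5-tetramethyl-1,3,2-dioxaborolane) F3.
- Two-fold Suzuki–Miyaura coupling of F3 with F1 (2.2 equiv; Pd(OAc)2, 2-dicyclohexylphosphino-2',6'-dimethoxybiphenyl, aq. K3PO4, THF, 40 °C, dark) would proceed through 4,4,5,5-tetramethyl-2-{(1E,3E,5E,7E,9E,11E,13E)-3,8,12-trimethyl-14-[(1S)-2,6,6-trimethylcyclohex-2-en-1-yl]tetradeca-1,3,5,7,9,11,13-heptaen-1-yl}-1,3,2-dioxaborolane F4 and should deliver 14.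

Step 3. The [1,2]-shift and simple protonation of the carbanion may compete with the [2,3]-shift, because the accepting ring carbon lies next to the quaternary gem-dimethyl carbon. The fallback sets out from 2 and comes back at 8, replacing the carbanionic [2,3]-shift by a thermal [3,3]-shift.
- 2 would be heated with triethyl orthoacetate and a trace of propanoic acid at 140 °C (Johnson–Claisen rearrangement). The ketene acetal 1-ethoxy-1-{[(1R)-2,4,4-trimethylcyclohex-2-en-1-yl]oxy}ethene F5 formed in the flask should rearrange suprafacially to ethyl 2-[(1S)-2,6,6-trimethylcyclohex-2-en-1-yl]acetate F6.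
- i-Bu2AlH (toluene, −78 °C) would give 2-[(1S)-2,6,6-trimethylcyclohex-2-en-1-yl]acetaldehyde F7.
- HC≡CMgBr (THF, 0 °C) would give 1-[(1S)-2,6,6-trimethylcyclohex-2-en-1-yl]but-3-yn-2-ol F8 as both carbinol epimers.
- MsCl/Et3N would give 1-[(1S)-2,6,6-trimethylcyclohex-2-en-1-yl]but-3-yn-2-yl methanesulfonate F9, from which DBU (THF, 23 °C) should eliminate towards C7 to give 8. The E isomer would be separated on AgNO3-impregnated silica gel.

Step 7. One of the two olefinations may give the Z iodoalkene, and the light-sensitive polyenyl diiodide may decompose during purification. The fallback sets out from 9 and comes back at 11, with the alkene geometry set by syn-hydrometalation of an alkyne instead of by the chromium carbenoid.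
- Corey–Fuchs olefination (CBr4, PPh3, CH2Cl2, 0 °C) would give (3E,5E,7E)-1,1,10,10-tetrabromo-3,8-dimethyldeca-1,3,5,7,9-pentaene F10.
- n-BuLi (THF, −78 °C) would give the dilithium salt [(3E,5E,7E)-3,8-dimethyldeca-3,5,7-triene-1,9-diyne-1,10-diyl]dilithium F11, which water protonates to (3E,5E,7E)-3,8-dimethyldeca-3,5,7-triene-1,9-diyne F12.
- Two-fold hydrozirconation with Cp2Zr(H)Cl (THF, 23 °C, dark) would give [(1E,3E,5E,7E,9E)-3,8-dimethyldeca-1,3,5,7,9-pentaene-1,10-diyl]bis[chlorobis(cyclopentadienyl)zirconium] F13, and I2 at −78 °C should cleave both C–Zr bonds with retention to give 11.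

**Further compounds**
F1 | step 8 | (6S)-6-[(1E,3E)-4-iodo-3-methylbuta-1,3-dien-1-yl]-1,5,5-trimethylcyclohex-1-ene | CC1=CCCC(C)(C)[C@@H]1/C=C/C(C)=C/I
F2 | step 8 | (2E,4E,6E,8E)-2,7-dimethyl-9-(4,4,5,5-tetramethyl-1,3,2-dioxaborolan-2-yl)nona-2,4,6,8-tetraenal | O=C/C(C)=C/C=C/C=C(C)/C=C/B1OC(C)(C)C(C)(C)O1
F3 | step 8 | 2,2'-[(1E,3E,5E,7E,9E)-3,8-dimethyldeca-1,3,5,7,9-pentaene-1,10-diyl]bis(4,4,5,5-tetramethyl-1,3,2-dioxaborolane) | CC1(C)OB(/C=C/C(C)=C/C=C/C=C(C)/C=C/B2OC(C)(C)C(C)(C)O2)OC1(C)C
F4 | step 8 | 4,4,5,5-tetramethyl-2-{(1E,3E,5E,7E,9E,11E,13E)-3,8,12-trimethyl-14-[(1S)-2,6,6-trimethylcyclohex-2-en-1-yl]tetradeca-1,3,5,7,9,11,13-heptaen-1-yl}-1,3,2-dioxaborolane | CC1=CCCC(C)(C)[C@@H]1/C=C/C(C)=C/C=C/C(C)=C/C=C/C=C(C)/C=C/B1OC(C)(C)C(C)(C)O1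
F5 | step 3 | 1-ethoxy-1-{[(1R)-2,4,4-trimethylcyclohex-2-en-1-yl]oxy}ethene | C=C(OCC)O[C@@H]1CCC(C)(C)C=C1C
F6 | step 3 | ethyl 2-[(1S)-2,6,6-trimethylcyclohex-2-en-1-yl]acetate | CC1=CCCC(C)(C)[C@@H]1CC(=O)OCC
F7 | step 3 | 2-[(1S)-2,6,6-trimethylcyclohex-2-en-1-yl]acetaldehyde | CC1=CCCC(C)(C)[C@@H]1CC=O
F8 | step 3 | 1-[(1S)-2,6,6-trimethylcyclohex-2-en-1-yl]but-3-yn-2-ol | CC1=CCCC(C)(C)[C@@H]1CC(O)C#C
F9 | step 3 | 1-[(1S)-2,6,6-trimethylcyclohex-2-en-1-yl]but-3-yn-2-yl methanesulfonate | CC1=CCCC(C)(C)[C@@H]1CC(OS(C)(=O)=O)C#C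
F10 | step 7 | (3E,5E,7E)-1,1,10,10-tetrabromo-3,8-dimethyldeca-1,3,5,7,9-pentaene | BrC(Br)=C/C(C)=C/C=C/C=C(C)/C=C(Br)Br
F11 | step 7 | [(3E,5E,7E)-3,8-dimethyldeca-3,5,7-triene-1,9-diyne-1,10-diyl]dilithium | [Li]C#C/C(C)=C/C=C/C=C(C)/C#C[Li]
F12 | step 7 | (3E,5E,7E)-3,8-dimethyldeca-3,5,7-triene-1,9-diyne | C#C/C(C)=C/C=C/C=C(C)/C#C
F13 | step 7 | [(1E,3E,5E,7E,9E)-3,8-dimethyldeca-1,3,5,7,9-pentaene-1,10-diyl]bis[chlorobis(cyclopentadienyl)zirconium] (cyclopentadienyl rings drawn sigma-bonded) | Cl[Zr](C1C=CC=C1)(C1C=CC=C1)/C=C/C(C)=C/C=C/C=C(C)/C=C/[Zr](Cl)(C1C=CC=C1)C1C=CC=C1
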